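At early times both runs crept. Gamma's target then rose at 0.174 min⁻¹ of the charge between its second and third readings, but at 0.0830 min⁻¹ between the last two. So I read a brake, the fall of the logarithm of the rate per minute, of 0.887 min⁻¹. Gamma's target at the middle of that last window, plus that rate over the brake, came to 29.8%: this sum is the ceiling, what a rate dying at that pace can reach.

| setting | alpha | gamma | flask |
|---|---|---|---|
| substrate | 0.016 M | 0.016 M | 0.016 M |
| reagent in the second phase | 0.048 M | 0.096 M | 0.0480 M |
| remark | the very flask that is asked about, followed so far | run made earlier |  |
| time |  |  | 6.0 min |
| volume of the second phase over the first |  |  | 0.50 |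

- alpha (time / s: target / %): 15.0: 1.7; 30.0: 0.8; 50.0: 2.5; 60.0: 3.9
- gamma (time / min: target / %): 0.333: 1.1; 0.833: 4.7; 1.50: 16.3; 2.50: 24.6

(each reading ± 1 percentage point)

- in the second phase: reagent in the second phase; everything else is in the first
- charges count per volume of the first phase; a concentration in a rate is the amount of a species over the volume of its own phase; every rate counts per litre of the first phase
- the numbers in the tables scatter by 1 percentage point (one standard deviation)
- the earlier runs hold the two phases in the same ratio of volumes as the flask asked about

* amount of target at 6.0 min, in percent of the substrate charged
* the change that raises the amount of target at 6.0 min, in percent of the substrate charged most ("none" if none brings more than 2 percentage points) (Wednesday's / Saturday's / none)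
* amount of target at 6.0 min, in percent of the substrate charged, after Saturday's

- Wednesday's: doubling the amount of reagent in the second phase, all else as stated
- Saturday's: doubling the transfer coefficient of the reagent in the second phase, all else as stated

The flask asked about is alpha continued, and its reagent is half of gamma's. I assumed that both rate and brake halve, so their ratio and the ceiling stay. The flask's brake of 0.444 min⁻¹ then leaves a gap below the ceiling of 2.3 percentage points at 6.0 min, which gave me 27.5%. Gamma's own gap there is 0.27 points, so Wednesday's gains 2 points. I took Saturday's to bring the rate earlier under the same ceiling, so I put it near 29.8%, a gain of 2.3 points. Neither gain stood clear of the margin of 2 points, given readings that scatter by 1 point, and I chose none.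

The forecast said 35%, Wednesday's and 44%, with the words “Doubling transfer helps only as far as reaction competes with transfer”.

The flask gave 26.9% and none: Wednesday's moved target by −6.5 points, Saturday's by −0.88 points, to 26.0%.

    reagent in the reaction phase ⇌ reagent in the second phase, rate k1*([reagent in the reaction phase] - [reagent in the second phase]/K1) per volume of the first phase (partition coefficient = 1.70, kL = 0.170 min⁻¹)
    substrate + reagent in the reaction phase ⇌ target (K = 510 M⁻¹, k = 11.0 M⁻¹ min⁻¹)
    reagent in the reaction phase + target → over-reacted product (k = 6.40 M⁻¹ min⁻¹)
    reagent in the reaction phase + target → over-reaction product (k = 12.0 M⁻¹ min⁻¹)

The neighbouring flask is the same flask read at 10 min. There the same reckoning shrinks the gap to 0.39 points, so it gives 29.4%. The neighbour held 22.2%, which is 7.2 points lower, and its target had fallen since 6.0 min instead of closing on the ceiling, while over-reaction product stood at 32.0%.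

All runs are calculated for an exercise; the scatter is artificial.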